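**Retrosynthetic overview**

- The target is cut into two molecules of one monomer, labda-8(17),12E,14-trien-18-ol, by a head-to-head, endo [4+2] dimerisation (bonds C12–C14′ and C15–C15′). The central cyclohexene is the last ring formed.
- The diene is never handled. It is released in the dimerisation flask by cheletropic loss of SO2 from a 2-alkyl-3-methyl-3-sulfolene installed in the first step.
- Both decalin rings (bonds C4–C5 and C9–C10, four stereocentres, the 8(17)-alkene) come from one epoxide-triggered chair–chair polyene bicyclisation of an acyclic (E,E)-epoxy alcohol. The C3–OH left by the trigger is then excised through a cyclic thionocarbonate.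
- The epoxy alcohol comes from E-selective ω-hydroxylation (this oxygen becomes the equatorial C18–OH) and Sharpless epoxidation of a farnesyl-sulfolene, itself made from farnesyl bromide and 3-methyl-3-sulfolene.
- Ring order: sulfolene (purchased, sacrificial), then rings A and B together, then the central cyclohexene.

Assumption: the sulfolene C2 stereocentre (later C12) is formed racemic, carried as a ~1:1 epimer mixture (left undefined in the SMILES) and destroyed in step 7; labdane numbering is used, with C18 the equatorial CH2O on C4 and sulfolene C2–C5 becoming C12–C15.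

**Step 1**
Reactants: 1 (2E,6E)-farnesyl bromide; 2 3-methyl-3-sulfolene
Product: 3 2-[(2E,6E)-farnesyl]-3-methyl-2,5-dihydrothiophene 1,1-dioxide
Conditions: LiHMDS (1.05 equiv) added to 1 + 2, THF/DMPU (4:1), −78 °C; AcOH quench at −78 °C
Reagents that add atoms: none
Why: α-sulfonyl carbanion alkylation (SN2); 2 is deprotonated at C2 because the allyl anion then places its charge on the unsubstituted C4, in-situ trapping at −78 °C outruns ring-opening of the anion, the bromide reacts at C1 with its 2E,6E geometry intact, and the new ring stereocentre is racemic and erased in step 7.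

**Step 2**
Reactants: 3 farnesyl sulfolene
Product: 4 2-[(2E,6E,10E)-12-hydroxy-3,7,11-trimethyldodeca-2,6,10-trienyl]-3-methyl-2,5-dihydrothiophene 1,1-dioxide
Conditions: SeO2 (0.1 equiv), t-BuOOH (3 equiv), salicylic acid (0.1 equiv), CH2Cl2, 0 °C to rt, stopped near 50% conversion, 3 recycled
Reagents that add atoms: tert-butyl hydroperoxide, CC(C)(C)OO (net oxygen source); selenium dioxide, O=[Se]=O (catalytic carrier of that oxygen)
Why: Sharpless SeO2/t-BuOOH allylic oxidation (ene reaction then [2,3]-sigmatropic shift) attacks the most electron-rich, least hindered trisubstituted alkene, the terminal isopropylidene, at its E-methyl group, so the CH2OH is trans to the chain and later becomes the equatorial C18.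

**Step 3**
Reactants: 4 ω-hydroxy farnesyl sulfolene
Product: 5 2-{(2E,6E)-9-[(2S,3S)-3-(hydroxymethyl)-3-methyloxiran-2-yl]-3,7-dimethylnona-2,6-dienyl}-3-methyl-2,5-dihydrothiophene 1,1-dioxide
Conditions: Ti(OiPr)4 (10 mol %), L-(+)-diethyl tartrate (12 mol %), t-BuOOH (2 equiv, decane), 4 Å MS, CH2Cl2, −25 °C
Reagents that add atoms: tert-butyl hydroperoxide, CC(C)(C)OO
Why: Sharpless asymmetric epoxidation; only the alkene of the allylic alcohol reacts and L-(+)-tartrate delivers oxygen to the face that gives the (2S,3S)-epoxy alcohol (labdane C3 S, C4 S), typically ≥95% ee for E-2-methyl-2-alken-1-ols.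

**Step 4**
Reactants: 5 (2S,3S)-epoxy alcohol
Product: 8 sulfolene-masked labd-8(17)-ene-3β,18-diol (3S,4R,5R,9S,10R), via epoxy TMS ether 6 (not isolated), via bicyclic bis-TMS ether 7 (not isolated)
Conditions: TMSCl (5 equiv), 2,4,6-collidine (8 equiv), THF, rt, 30 min; then Cp2TiCl2 (0.2 equiv), Mn dust (8 equiv), THF (0.03 M), rt, 16 h; then 1 M HCl/THF, 0 °C
Reagents that add atoms: none
Why: Ti(III)-catalysed reductive epoxide opening (Nugent–RajanBabu type) gives the tertiary C4 radical, which closes rings A and B by two 6-endo radical additions through an all-chair transition state anchored by the equatorial C3–O[Ti] of the (3S)-epoxide, so C5 (α-H), C10 (β-CH3) and C9 (β-CH2) are set relative to C3, the bulkier CH2OTMS on the planar C4 radical is expected to take the equatorial (4α, C18) position, and Cp2TiCl trapping with β-hydride elimination of the C8 radical gives the exocyclic 8(17)-alkene.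

**Step 5**
Reactants: 8 3β,18-diol
Product: 9 3,18-O-thiocarbonyl derivative of 8 (cyclic 1,3-dioxane-2-thione)
Conditions: 1,1′-thiocarbonyldiimidazole (1.5 equiv), DMAP (0.1 equiv), THF, 60 °C
Reagents that add atoms: 1,1′-thiocarbonyldiimidazole, S=C(n1ccnc1)n1ccnc1
Why: thiocarbonyl transfer to a 1,3-diol; the equatorial 3β-OH and the equatorial 4α-CH2OH are gauche and close a six-membered cyclic thionocarbonate without touching any stereocentre.

**Step 6**
Reactants: 9 cyclic thionocarbonate
Product: 11 sulfolene-masked labd-8(17)-en-18-ol (4R,5R,9S,10R), via S-silyl thiocarbonate 10 (not isolated)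
Conditions: (Me3Si)3SiH (1.5 equiv), Et3B (0.3 equiv)/air, toluene, rt; then MeOH/H2O (9:1), rt
Reagents that add atoms: none
Why: Barton–McCombie-type radical deoxygenation of a cyclic thionocarbonate; silyl-radical addition to C=S is followed by β-scission of the C–O bond that gives the more stable secondary C3 radical rather than the primary C18 radical, Si–H transfers hydrogen, and hydrolysis of the S–Si bond with loss of COS frees the primary C18–OH under base-free room-temperature conditions that leave C4 and the sulfolene untouched.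

**Step 7**
Reactants: 11 sulfolene-masked labd-8(17)-en-18-ol (two molecules)
Product: 13 CNP0194625.1 (target), via labda-8(17),12E,14-trien-18-ol 12 (not isolated)
Conditions: neat melt, BHT (5 mol %), 2,6-lutidine (10 mol %), 130 °C, Ar sweep, 2 h; then sealed, 150 °C, 36 h; silica, then preparative HPLC
Reagents that add atoms: none
Why: retro-cheletropic SO2 extrusion (disrotatory, the C2 substituent rotating outward) gives only the 12E diene, which undergoes thermal Diels–Alder dimerisation in which the C12=C13–C14=C15 diene of one molecule adds the C14′=C15′ vinyl group of a second, bonding first through the unsubstituted termini (C15–C15′) to give the observed regiochemistry and through the endo transition state to give the cis C12/C14′ ring; the decalins are too remote to bias the face, so the (1S,6S) target forms together with its (1R,6R) endo isomer (about 1:1) and exo isomers and is separated.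

**Compound list**

1 | (2E,6E)-farnesyl bromide, (2E,6E)-1-bromo-3,7,11-trimethyldodeca-2,6,10-triene | CC(C)=CCC/C(C)=C/CC/C(C)=C/CBr | starting material
2 | 3-methyl-3-sulfolene, 3-methyl-2,5-dihydrothiophene 1,1-dioxide | CC1=CCS(=O)(=O)C1 | starting material
3 | 2-[(2E,6E)-3,7,11-trimethyldodeca-2,6,10-trienyl]-3-methyl-2,5-dihydrothiophene 1,1-dioxide (racemic at ring C2) | CC(C)=CCC/C(C)=C/CC/C(C)=C/CC1C(C)=CCS1(=O)=O | intermediate
4 | 2-[(2E,6E,10E)-12-hydroxy-3,7,11-trimethyldodeca-2,6,10-trienyl]-3-methyl-2,5-dihydrothiophene 1,1-dioxide | OC/C(C)=C/CC/C(C)=C/CC/C(C)=C/CC1C(C)=CCS1(=O)=O | intermediate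
5 | 2-{(2E,6E)-9-[(2S,3S)-3-(hydroxymethyl)-3-methyloxiran-2-yl]-3,7-dimethylnona-2,6-dienyl}-3-methyl-2,5-dihydrothiophene 1,1-dioxide | OC[C@]1(C)O[C@H]1CC/C(C)=C/CC/C(C)=C/CC1C(C)=CCS1(=O)=O | intermediate
6 | O-trimethylsilyl ether of 5 | C[Si](C)(C)OC[C@]1(C)O[C@H]1CC/C(C)=C/CC/C(C)=C/CC1C(C)=CCS1(=O)=O | intermediate (not isolated)
7 | 3,18-bis-O-trimethylsilyl ether of 8 | C=C1CC[C@H]2[C@](C)(CO[Si](C)(C)C)[C@@H](O[Si](C)(C)C)CC[C@]2(C)[C@H]1CC1C(C)=CCS1(=O)=O | intermediate (not isolated)
8 | (1R,2S,4aR,5S,8aR)-1-(hydroxymethyl)-1,4a-dimethyl-6-methylidene-5-[(3-methyl-1,1-dioxo-2,5-dihydrothiophen-2-yl)methyl]decahydronaphthalen-2-ol (labdane 3S,4R,5R,9S,10R; 3β-OH and 18-OH both equatorial) | C=C1CC[C@H]2[C@](C)(CO)[C@@H](O)CC[C@]2(C)[C@H]1CC1C(C)=CCS1(=O)=O | intermediate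
9 | 3,18-O-thiocarbonyl derivative of 8 (cyclic thionocarbonate bridging O3 and O18) | C=C1CC[C@H]2[C@](C)(COC(=S)O3)[C@@H]3CC[C@]2(C)[C@H]1CC1C(C)=CCS1(=O)=O | intermediate
10 | 18-O-{[tris(trimethylsilyl)silyl]sulfanylcarbonyl} derivative of 11 | C=C1CC[C@H]2[C@](C)(COC(=O)S[Si]([Si](C)(C)C)([Si](C)(C)C)[Si](C)(C)C)CCC[C@]2(C)[C@H]1CC1C(C)=CCS1(=O)=O | intermediate (not isolated)
11 | [(1R,4aR,5S,8aR)-1,4a-dimethyl-6-methylidene-5-[(3-methyl-1,1-dioxo-2,5-dihydrothiophen-2-yl)methyl]decahydronaphthalen-1-yl]methanol (labdane 4R,5R,9S,10R) | C=C1CC[C@H]2[C@](C)(CO)CCC[C@]2(C)[C@H]1CC1C(C)=CCS1(=O)=O | intermediate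
12 | labda-8(17),12E,14-trien-18-ol, [(1R,4aR,5S,8aR)-1,4a-dimethyl-6-methylidene-5-[(2E)-3-methylpenta-2,4-dienyl]decahydronaphthalen-1-yl]methanol | C=C1CC[C@H]2[C@](C)(CO)CCC[C@]2(C)[C@H]1C/C=C(\C)C=C | intermediate (not isolated)
13 | CNP0194625.1: (1S,6S)-cis-2-methylcyclohex-2-ene whose C1 carries CH2 bound to C9 of one 18-hydroxylabd-8(17)-ene unit and whose C6 carries the (E)-C(CH3)=CH–CH2 chain bound to C9′ of the second unit; both decalins 4R,5R,9S,10R | C=C1CC[C@H]2[C@](C)(CO)CCC[C@]2(C)[C@H]1C/C=C(\C)[C@H]1CCC=C(C)[C@H]1C[C@H]1C(=C)CC[C@H]2[C@](C)(CO)CCC[C@]12C | target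

**Step count and risk**

Total steps: 7. Longest linear sequence: 7 (1 or 2 to 13).

The three steps most likely to fail:

Step 7 (unmasking and dimerisation). Regiochemistry should be good, but the endo/exo ratio is likely only 1–2:1 and the two faces are not distinguished. The target is therefore expected to be about 20–25% of the dimer fraction, roughly 10–15% isolated, alongside oligomers. The fallback makes the cycloaddition intramolecular. It sets out from 11: two molecules are joined through their C18 oxygens with iPr2SiCl2 (0.5 equiv) and imidazole in DMF to give the bis(sulfolene) diisopropylsilylene bis-ether F1. Heating F1 at 0.005 M in 1,2-dichlorobenzene at 160 °C removes both SO2 units to give the tethered bis-diene F2, which is not isolated and closes by an intramolecular Diels–Alder reaction through a 19-membered ring to the silyl-bridged cycloadduct F3. High dilution suppresses oligomers, and the tether restricts which of the pairings can reach a transition state. Which endo diastereomer it favours has to be found by experiment, and the tether length can be varied if it is the wrong one. TBAF/AcOH in THF removes the silicon bridge from F3 and the route comes back at 13.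

Step 4 (radical bicyclisation). Bicyclisations of this type usually give 30–45%. The C4 configuration rests on a conformational preference of a planar radical, and the C8 radical could be intercepted by the sulfolene alkene. The fallback is a cationic closure that is stereospecific at C4. It sets out from 5: TBSCl and imidazole give the epoxy silyl ether F4. MeAlCl2 (3 equiv) in CH2Cl2 at −78 °C then triggers a Lewis-acid epoxide-opening polyene cyclisation, in which C5 attacks C4 anti to the breaking C–O bond through the chair–chair fold, so the E-CH2OTBS group must end equatorial. This gives the 3β-hydroxy-18-silyloxy bicycle F5. Termination is less selective here, so the exocyclic alkene has to be separated from double-bond isomers on AgNO3–silica. TBAF/AcOH converts F5 into the diol and the route comes back at 8.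

Step 2 (SeO2 oxidation). Site selectivity among three trisubstituted alkenes and over-oxidation limit the yield to about 35–45% per pass. The fallback builds the oxygenated terminus by olefination instead of C–H oxidation. It sets out from 3: NBS in THF/H2O at 0 °C gives the terminal bromohydrin F6 (van Tamelen terminal selectivity). K2CO3 in MeOH closes it to the racemic terminal epoxide F7. H5IO6 in THF/H2O cleaves F7 to the trisnor aldehyde F8. Ph3P=C(CH3)CO2Et in CH2Cl2 gives the ethyl (E)-2-methyl-enoate F9 with high E selectivity. DIBAL-H in CH2Cl2 at −78 °C reduces the ester and the route comes back at 4.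

**Further compounds**

F1 | step 7 | bis{[sulfolene-masked labd-8(17)-en-18-yl]oxy}diisopropylsilane | C=C1CC[C@H]2[C@](C)(CO[Si](C(C)C)(C(C)C)OC[C@]3(C)CCC[C@]4(C)[C@@H](CC5C(C)=CCS5(=O)=O)C(=C)CC[C@@H]34)CCC[C@]2(C)[C@H]1CC1C(C)=CCS1(=O)=O
F2 | step 7 | bis{[(12E)-labda-8(17),12,14-trien-18-yl]oxy}diisopropylsilane | C=C1CC[C@H]2[C@](C)(CO[Si](C(C)C)(C(C)C)OC[C@]3(C)CCC[C@]4(C)[C@@H](C/C=C(\C)C=C)C(=C)CC[C@@H]34)CCC[C@]2(C)[C@H]1C/C=C(\C)C=C
F3 | step 7 | 18,18′-O-(diisopropylsilylene) derivative of 13 | C=C1CC[C@H]2[C@](C)(CO[Si]3(C(C)C)C(C)C)CCC[C@]2(C)[C@H]1C/C=C(\C)[C@H]1CCC=C(C)[C@H]1C[C@H]1C(=C)CC[C@H]2[C@](C)(CO3)CCC[C@]12C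
F4 | step 4 | O-tert-butyldimethylsilyl ether of 5 | CC(C)(C)[Si](C)(C)OC[C@]1(C)O[C@H]1CC/C(C)=C/CC/C(C)=C/CC1C(C)=CCS1(=O)=O
F5 | step 4 | 18-O-tert-butyldimethylsilyl ether of 8 | C=C1CC[C@H]2[C@](C)(CO[Si](C)(C)C(C)(C)C)[C@@H](O)CC[C@]2(C)[C@H]1CC1C(C)=CCS1(=O)=O
F6 | step 2 | 2-[(2E,6E)-10-bromo-11-hydroxy-3,7,11-trimethyldodeca-2,6-dienyl]-3-methyl-2,5-dihydrothiophene 1,1-dioxide | CC(C)(O)C(Br)CC/C(C)=C/CC/C(C)=C/CC1C(C)=CCS1(=O)=O
F7 | step 2 | 2-[(2E,6E)-9-(3,3-dimethyloxiran-2-yl)-3,7-dimethylnona-2,6-dienyl]-3-methyl-2,5-dihydrothiophene 1,1-dioxide (racemic epoxide) | CC1(C)OC1CC/C(C)=C/CC/C(C)=C/CC1C(C)=CCS1(=O)=O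
F8 | step 2 | (4E,8E)-4,8-dimethyl-10-(3-methyl-1,1-dioxo-2,5-dihydrothiophen-2-yl)deca-4,8-dienal | O=CCC/C(C)=C/CC/C(C)=C/CC1C(C)=CCS1(=O)=O
F9 | step 2 | ethyl (2E,6E,10E)-2,6,10-trimethyl-12-(3-methyl-1,1-dioxo-2,5-dihydrothiophen-2-yl)dodeca-2,6,10-trienoate | CCOC(=O)/C(C)=C/CC/C(C)=C/CC/C(C)=C/CC1C(C)=CCS1(=O)=O
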